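## The problem

The target is a 17-membered cyclophane of four benzene rings joined in the order A–O–B–CH2CH2–C–O–D–CH2CH2–A. Ring A is meta-bridged and carries two adjacent hydroxyls next to its ether oxygen, ring B is a para-phenylene, ring C is ortho-bridged with a catechol next to its ether oxygen, and ring D is an otherwise unsubstituted ortho-phenylene. There is no stereocentre, so the task is one of connectivity, ring closure and chemoselectivity. The two catechol units are easily oxidised to ortho-quinones and bind metals, so all four hydroxyls should travel as methyl ethers and be freed last. The A–O–B ether and both ethano bridges are routine (a para-activated fluoroarene, olefination/hydrogenation, alkylation). The C–O–D ether is the hard bond: the ring C oxygen is flanked by the bridge carbon and an oxygenated carbon, and the ring D carbon has an ortho alkyl group and no activating substituent. The enabling feature is that ring D carries only the ether oxygen and the CH2CH2 chain, on adjacent carbons. These map onto C3 and C2 of a 2-alkyl-3-chlorocyclohex-2-enone made from cyclohexane-1,3-dione, whose sp2 C3 accepts even a hindered phenoxide by addition–elimination. The leftover carbonyl carbon C1 becomes the ring D CH next to the alkyl-bearing carbon, so its oxygen must be removed after aromatisation.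

## Retrosynthesis

**Unmasking.** The target 23 is cut at its four O–CH3 bonds to the tetramethyl ether 22. Methyl ethers are preferred to benzyl or silyl groups because they survive hydrogenation, oxalyl chloride, carbonate base, iodine and palladium. The forward step needs only that BBr3 cleaves alkyl–O and not aryl–O bonds.

**Ring D back to a cyclohexenone.** Arene 22 is traced to aryl triflate 21, phenol 20 and the macrocyclic 3-aryloxy-2-alkylcyclohex-2-enone 18. The phenol oxygen of 20 is the carbonyl oxygen of 18, so no carbon has to be added or moved. The forward direction asks for dehydrogenation of a vinylogous ester to a phenol and reductive removal of one phenolic oxygen while four methyl ethers stay.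

**Key disconnection.** In 18 the bond between the ring C oxygen and C3 of the enone is cut, giving the seco phenol chloroenone 16.
- Cutting the A–O–B ether instead would need SNAr on a ring B that has lost its activating formyl group.
- Cutting an ethano bridge (macrocyclising olefination) would leave the hindered C–O–D ether to be made by intermolecular arylation.
- The chosen cut turns the worst bond of the molecule into an acyl-type substitution and removes the macrocycle; 16 is a linear array of three arenes and one chloroenone.
- The forward reaction must deliver O-attack at the β-carbon and ring closure in preference to oligomerisation.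

**Chloroenone from dione.** Chloroenone 16 comes from the 2-alkylcyclohexane-1,3-dione 15 by exchange of the enolic OH for chlorine. The dione is symmetric, so no regiochemistry arises. The forward step must activate the vinylogous acid in the presence of a free, hindered phenol.

**The A–D bridge.** Dione 15 is the hydrogenation product of stilbene benzyl ether 14, and 14 is cut at the bond between C2 of the dione and the bridge CH2, giving arylacetaldehyde 11 and cyclohexane-1,3-dione 12. Reductive alkylation is preferred to alkylating the dione with a 2-arylethyl halide, which suffers O-alkylation and elimination. One hydrogenation then saturates the B–C bridge and frees the ring C phenol.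

**The B–C bridge.** Aldehyde 11 is the hydrolysis product of enol ether 10, whose stilbene C=C is cut to aldehyde 8 and phosphonium salt 4 (through ylide 9). Carrying the ring A aldehyde as a methyl enol ether keeps it inert to the ylide and to base, and it is revealed by dilute acid when needed.

**The A–O–B ether.** Aldehyde 8 is cut at the ring B C–O bond to phenol 6 and 4-fluorobenzaldehyde 7, and 6 comes from 3-hydroxy-4,5-dimethoxybenzaldehyde 5 by one-carbon homologation. Homologating before the SNAr means the two formyl-level carbons of rings A and B are never present as two aldehydes.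

**Ring C fragment.** Phosphonium salt 4 comes from alcohol 3, aldehyde 2 and 2-hydroxy-3,4-dimethoxybenzaldehyde 1. The benzyl ether is chosen because the hydrogenation to 15 removes it at no extra cost.

## Roads not taken

**Alternative 1:** Transannular Fries shift.
- Cut: the bond between ring A (carbon para to its central oxygen) and the carbon that becomes the ring A-side CH2 of the A–D bridge.
- Forward: macrolactone A1 (ring A central oxygen acylated by the ring D arylacetic acid) is treated with BF3·OEt2; the acyl group moves to the para carbon to give the keto cyclophane A2.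
- Merits: macrolactonisation is dependable; both ortho positions of that oxygen are blocked, so only para migration is possible; ring D is aromatic throughout. After ketone reduction the endgame would be about two steps shorter than the chosen one.
- Weak points: a para Fries shift needs the acyl fragment to leave the oxygen and reach a carbon four atoms away across the ring. That favours dissociation, with crossover, oligomers or simple ester cleavage. Arylacetyl fragments also tend to form ketenes, and BF3 may attack the methyl ethers. Above all, A1 already contains the C–O–D ether, which would have to be made by the hindered arylation this plan avoids.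
- Comparison: the chosen plan pays with three extra steps after ring closure, but closes the ring with a bond-forming type known for this bond and removes the hard arylation.

**Alternative 2:** Ring B by cobalt-catalysed Diels–Alder.
- Cut: two C–C bonds of ring B.
- Forward: the buta-1,3-dien-2-yl ether and terminal alkyne of A3 react under CoBr2(dppe), zinc and ZnI2 to give A4, in which ring B is a 1,4-cyclohexadiene and the macrocycle is closed; oxidation then aromatises ring B.
- Merits: two C–C bonds, one arene and the macrocycle in one neutral step. In complexity gained per step it is better than the chosen route.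
- Weak points: the 2-aryloxybutadiene on the hindered ring A oxygen has no simple preparation and is acid-labile. The tethered, macrocyclising version has no close precedent, and the tether may override the usual para regiochemistry. Low-valent cobalt can also trimerise the alkyne. The C–O–D ether is again left to conventional arylation.
- Comparison: the chosen plan is less elegant in ring B, which it buys as 4-fluorobenzaldehyde, but every step is a known reaction type.

**Alternative 3:** Biomimetic oxidative phenol coupling.
- Cut: the ring A C–O bond of the A–O–B ether.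
- Forward: Tl(NO3)3 (trivalent thallium) oxidises the 2,6-dibromophenol of A5, the dichlorophenol oxygen attacks a bromine-bearing ortho carbon, and zinc work-up gives A6.
- Merits: no activated aryl halide is needed, and the method is established for hindered diaryl ether macrocycles.
- Weak points: it solves the easy ether, which the chosen route makes in one SNAr step. It needs stoichiometric toxic thallium. The remaining bromine of A6 sits where the target needs a hydroxyl, and two chlorines must be removed. The dimethoxy ring C may be oxidised as well, and the C–O–D ether is still made by arylation.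
- Comparison: it is closer to the likely biogenesis, but is longer and carries more baggage than the chosen plan.

Key step: step 11

Remark on the chemistry: the target has no stereocentre. The enol ether and stilbene double bonds in 6, 8, 10, 11, 13 and 14 are taken as E/Z mixtures and drawn without geometry, because each is later hydrolysed or hydrogenated.

## Route

Step 1
Reactants: 1 2-hydroxy-3,4-dimethoxybenzaldehyde
Product: 2 2-(benzyloxy)-3,4-dimethoxybenzaldehyde
Conditions: BnBr, K2CO3, DMF, 60 °C
Reagents that add atoms: benzyl bromide, BrCc1ccccc1
Why: Williamson O-benzylation of the only acidic OH; benzyl is chosen because the hydrogenation of step 9 removes it.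

Step 2
Reactants: 2 2-(benzyloxy)-3,4-dimethoxybenzaldehyde
Product: 3 [2-(benzyloxy)-3,4-dimethoxyphenyl]methanol
Conditions: NaBH4, MeOH, 0 °C
Reagents that add atoms: none
Why: Borohydride reduction of an aryl aldehyde to the benzylic alcohol; the ethers are inert.

Step 3
Reactants: 3 [2-(benzyloxy)-3,4-dimethoxyphenyl]methanol
Product: 4 [2-(benzyloxy)-3,4-dimethoxybenzyl]triphenylphosphonium bromide
Conditions: PPh3·HBr, MeCN, reflux
Reagents that add atoms: triphenylphosphine hydrobromide, Br.c1ccc(cc1)P(c1ccccc1)c1ccccc1
Why: The electron-rich benzylic alcohol ionises under the acidic phosphine salt and is trapped by triphenylphosphine, so the labile benzylic bromide is never isolated; the aryl benzyl ether is stable here.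

Step 4
Reactants: 5 3-hydroxy-4,5-dimethoxybenzaldehyde
Product: 6 2,3-dimethoxy-5-(2-methoxyethenyl)phenol (E/Z mixture)
Conditions: MeOCH2PPh3Cl, KOtBu (excess), THF, 0 °C to rt; aq. NH4Cl
Reagents that add atoms: (methoxymethyl)triphenylphosphonium chloride, COC[P+](c1ccccc1)(c1ccccc1)c1ccccc1.[Cl-]
Why: Wittig methoxymethylenation (one-carbon homologation); an extra equivalent of base holds 5 as its potassium salt, and because the oxygen is meta to the formyl group the aldehyde stays electrophilic. The mild work-up keeps the enol ether.

Step 5
Reactants: 6 2,3-dimethoxy-5-(2-methoxyethenyl)phenol; 7 4-fluorobenzaldehyde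
Product: 8 4-[2,3-dimethoxy-5-(2-methoxyethenyl)phenoxy]benzaldehyde (E/Z mixture)
Conditions: K2CO3, DMF, 130 °C
Reagents that add atoms: none
Why: SNAr of the potassium salt of 6 at the C–F carbon activated by the para formyl group; the enol ether is stable to base, so ring A stays masked while ring B carries the only aldehyde.

Step 6
Reactants: 4 [2-(benzyloxy)-3,4-dimethoxybenzyl]triphenylphosphonium bromide; 8 4-[2,3-dimethoxy-5-(2-methoxyethenyl)phenoxy]benzaldehyde
Product: 10 2-(benzyloxy)-3,4-dimethoxy-1-(2-{4-[2,3-dimethoxy-5-(2-methoxyethenyl)phenoxy]phenyl}ethenyl)benzene (stilbene enol ether; E/Z mixture), via benzylidenephosphorane 9 (not isolated)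
Conditions: KOtBu, THF, 0 °C to rt
Reagents that add atoms: none
Why: Wittig olefination of the semi-stabilised ylide 9 with the ring B aldehyde forms the B–C bridge; alkene geometry is irrelevant and the enol ether is inert to ylide and base.

Step 7
Reactants: 10 stilbene enol ether
Product: 11 {3-[4-(2-[2-(benzyloxy)-3,4-dimethoxyphenyl]ethenyl)phenoxy]-4,5-dimethoxyphenyl}acetaldehyde
Conditions: 2 M HCl, THF, rt; used at once
Reagents that add atoms: water, O
Why: Acid hydrolysis of the methyl enol ether (C-protonation, water capture, loss of methanol) gives the arylacetaldehyde; the benzyl ether and stilbene tolerate dilute acid. The aldehyde is not stored because it enolises easily.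

Step 8
Reactants: 11 arylacetaldehyde; 12 cyclohexane-1,3-dione
Product: 14 2-[2-(3-{4-[2-(2-benzyloxy-3,4-dimethoxyphenyl)ethenyl]phenoxy}-4,5-dimethoxyphenyl)ethyl]cyclohexane-1,3-dione, via alkylidene dione 13 (not isolated)
Conditions: Hantzsch ester (diethyl 2,6-dimethyl-1,4-dihydropyridine-3,5-dicarboxylate), L-proline (cat.), CH2Cl2, rt
Reagents that add atoms: none
Why: Organocatalytic three-component reductive alkylation: proline-mediated Knoevenagel condensation gives alkylidene dione 13, which the Hantzsch ester reduces by hydride transfer faster than a second dione can add. The unactivated stilbene and benzyl ether are not reduced.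

Step 9
Reactants: 14 stilbene benzyl ether dione
Product: 15 2-[2-(3-{4-[2-(2-hydroxy-3,4-dimethoxyphenyl)ethyl]phenoxy}-4,5-dimethoxyphenyl)ethyl]cyclohexane-1,3-dione
Conditions: H2 (1 atm), Pd/C, EtOAc–MeOH, rt
Reagents that add atoms: none
Why: Catalytic hydrogenation saturates the stilbene and hydrogenolyses the benzyl ether in one operation; the enolised 1,3-dione is not reduced under neutral conditions at ambient pressure. It has to come before chlorine is introduced.

Step 10
Reactants: 15 seco phenol dione
Product: 16 3-chloro-2-[2-(3-{4-[2-(2-hydroxy-3,4-dimethoxyphenyl)ethyl]phenoxy}-4,5-dimethoxyphenyl)ethyl]cyclohex-2-en-1-one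
Conditions: (COCl)2 (slight excess), DMF (cat.), CH2Cl2, 0 °C; aq. NaHCO3 work-up
Reagents that add atoms: oxalyl chloride, O=C(Cl)C(=O)Cl
Why: Known conversion of cyclic 1,3-diones into β-chloroenones: the enol is acylated like a carboxylic acid, chloride adds to the β-carbon, and CO, CO2 and HCl are lost. Without base the hindered, hydrogen-bonded phenol is far less nucleophilic, and any aryl chlorooxalate formed is cleaved in the bicarbonate wash.

Step 11
Reactants: 16 seco phenol chloroenone
Product: 18 macrocyclic 3-aryloxy-2-alkylcyclohex-2-enone (tetramethoxy cyclophane with future ring D as cyclohexenone), via caesium phenoxide 17 (not isolated)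
Conditions: Cs2CO3, DMF, 70 °C, slow addition of 16 (final ca. 1 mM)
Reagents that add atoms: none
Why: Cs2CO3 converts the ring C phenol into caesium phenoxide 17, whose oxygen adds to C3 (the chlorine-bearing β-carbon) of the enone; the resulting chloro enolate expels chloride and restores conjugation as a vinylogous aryl ester. The closest known reaction type is the intermolecular addition–elimination of phenoxides on 3-chlorocyclohex-2-enones (vinylogous acyl substitution), here run within one molecule. The 17-membered ring closes by a 17-endo-trig addition, since the attacked C2=C3 bond lies inside the new ring, followed by loss of chloride. No stereocentre is formed. O- over C-attack of the ambident phenoxide is favoured by the hard vinylogous acyl chloride, the caesium counter-ion and the dipolar aprotic solvent. Conjugate over carbonyl addition follows because 1,2-addition is reversible and unproductive, while β-addition is pulled forward by chloride loss. Ring closure over oligomerisation is addressed by slow addition into a dilute, warm suspension of the base. The trigonal β-carbon is approached from above the ring plane, so the substituents flanking the phenoxide matter much less than in an aryl halide coupling, and nothing else in 16 is nucleophilic or base-labile.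

Step 12
Reactants: 18 macrocyclic enone
Product: 20 macrocyclic ring D phenol (OH on ring D next to the bridge-bearing carbon, on the side away from the ether oxygen; rings A and C as dimethyl ethers), via 6-iodo enone 19 (not isolated)
Conditions: I2 (cat.), DMSO, 100 °C
Reagents that add atoms: none
Why: Iodine-mediated dehydrogenative aromatisation of a cyclohexenone: α′-iodination through the dienol gives 19, loss of HI gives the cross-conjugated dienone, and tautomerisation gives the phenol. DMSO reoxidises HI to I2, so only a catalytic amount of electrophilic iodine meets the electron-rich rings.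

Step 13
Reactants: 20 macrocyclic ring D phenol
Product: 21 macrocyclic ring D aryl triflate
Conditions: Tf2O, pyridine, CH2Cl2, 0 °C
Reagents that add atoms: trifluoromethanesulfonic anhydride, O=S(=O)(OS(=O)(=O)C(F)(F)F)C(F)(F)F
Why: O-sulfonylation of the only free hydroxyl in the molecule; all other oxygens are methyl or diaryl ethers.

Step 14
Reactants: 21 macrocyclic ring D aryl triflate
Product: 22 tetra-O-methyl ether of the target
Conditions: Pd(OAc)2, dppf, HCO2H, Et3N, DMF, 80 °C
Reagents that add atoms: none
Why: Palladium-catalysed formate reduction of an aryl triflate: zerovalent palladium formed in situ inserts into the C–OTf bond, formate replaces triflate and loses CO2 to give an aryl palladium hydride, and reductive elimination gives the arene. Methyl and diaryl ethers are untouched.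

Step 15
Reactants: 22 tetra-O-methyl ether of the target
Product: 23 CNP0114693.0 (target)
Conditions: BBr3, CH2Cl2, −78 °C to rt; then MeOH, H2O (under argon)
Reagents that add atoms: none
Why: Lewis-acid demethylation: BBr3 coordinates each methoxy oxygen and bromide attacks the methyl carbon (SN2), while the diaryl ether C–O bonds offer no sp3 carbon and survive. Hydrolysis frees the two catechols, which are handled with exclusion of air.

## Compound list

1 | 2-hydroxy-3,4-dimethoxybenzaldehyde | COc1ccc(C=O)c(O)c1OC | starting material
2 | 2-(benzyloxy)-3,4-dimethoxybenzaldehyde | COc1ccc(C=O)c(OCc2ccccc2)c1OC | intermediate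
3 | [2-(benzyloxy)-3,4-dimethoxyphenyl]methanol | COc1ccc(CO)c(OCc2ccccc2)c1OC | intermediate
4 | [2-(benzyloxy)-3,4-dimethoxybenzyl]triphenylphosphonium bromide | COc1ccc(C[P+](c2ccccc2)(c2ccccc2)c2ccccc2)c(OCc2ccccc2)c1OC.[Br-] | intermediate
5 | 3-hydroxy-4,5-dimethoxybenzaldehyde | COc1cc(C=O)cc(O)c1OC | starting material
6 | 2,3-dimethoxy-5-(2-methoxyethenyl)phenol (E/Z mixture) | COC=Cc1cc(O)c(OC)c(OC)c1 | intermediate
7 | 4-fluorobenzaldehyde | O=Cc1ccc(F)cc1 | starting material
8 | 4-[2,3-dimethoxy-5-(2-methoxyethenyl)phenoxy]benzaldehyde (E/Z mixture) | COC=Cc1cc(OC)c(OC)c(c1)Oc1ccc(C=O)cc1 | intermediate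
9 | [2-(benzyloxy)-3,4-dimethoxybenzylidene]triphenylphosphorane | COc1ccc(C=P(c2ccccc2)(c2ccccc2)c2ccccc2)c(OCc2ccccc2)c1OC | intermediate (not isolated)
10 | 2-(benzyloxy)-3,4-dimethoxy-1-(2-{4-[2,3-dimethoxy-5-(2-methoxyethenyl)phenoxy]phenyl}ethenyl)benzene (E/Z mixture) | COC=Cc1cc(OC)c(OC)c(c1)Oc1ccc(cc1)C=Cc1ccc(OC)c(OC)c1OCc1ccccc1 | intermediate
11 | {3-[4-(2-[2-(benzyloxy)-3,4-dimethoxyphenyl]ethenyl)phenoxy]-4,5-dimethoxyphenyl}acetaldehyde | O=CCc1cc(OC)c(OC)c(c1)Oc1ccc(cc1)C=Cc1ccc(OC)c(OC)c1OCc1ccccc1 | intermediate
12 | cyclohexane-1,3-dione | O=C1CCCC(=O)C1 | starting material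
13 | 2-[2-(3-{4-[2-(2-benzyloxy-3,4-dimethoxyphenyl)ethenyl]phenoxy}-4,5-dimethoxyphenyl)ethylidene]cyclohexane-1,3-dione | O=C1CCCC(=O)C1=CCc1cc(OC)c(OC)c(c1)Oc1ccc(cc1)C=Cc1ccc(OC)c(OC)c1OCc1ccccc1 | intermediate (not isolated)
14 | 2-[2-(3-{4-[2-(2-benzyloxy-3,4-dimethoxyphenyl)ethenyl]phenoxy}-4,5-dimethoxyphenyl)ethyl]cyclohexane-1,3-dione | O=C1CCCC(=O)C1CCc1cc(OC)c(OC)c(c1)Oc1ccc(cc1)C=Cc1ccc(OC)c(OC)c1OCc1ccccc1 | intermediate
15 | 2-[2-(3-{4-[2-(2-hydroxy-3,4-dimethoxyphenyl)ethyl]phenoxy}-4,5-dimethoxyphenyl)ethyl]cyclohexane-1,3-dione | O=C1CCCC(=O)C1CCc1cc(OC)c(OC)c(c1)Oc1ccc(cc1)CCc1ccc(OC)c(OC)c1O | intermediate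
16 | 3-chloro-2-[2-(3-{4-[2-(2-hydroxy-3,4-dimethoxyphenyl)ethyl]phenoxy}-4,5-dimethoxyphenyl)ethyl]cyclohex-2-en-1-one | ClC1=C(CCc2cc(OC)c(OC)c(c2)Oc2ccc(cc2)CCc2ccc(OC)c(OC)c2O)C(=O)CCC1 | intermediate
17 | caesium phenoxide of 16 | [Cs+].[O-]c1c(CCc2ccc(cc2)Oc2cc(CCC3=C(Cl)CCCC3=O)cc(OC)c2OC)ccc(OC)c1OC | intermediate (not isolated)
18 | macrocyclic 3-aryloxy-2-alkylcyclohex-2-enone (tetramethoxy cyclophane, future ring D as cyclohexenone) | O=C1CCCC2=C1CCc1cc(OC)c(OC)c(c1)Oc1ccc(cc1)CCc1ccc(OC)c(OC)c1O2 | intermediate
19 | 6-iodo derivative of 18 (iodine on the CH2 next to the carbonyl) | O=C1C(I)CCC2=C1CCc1cc(OC)c(OC)c(c1)Oc1ccc(cc1)CCc1ccc(OC)c(OC)c1O2 | intermediate (not isolated)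
20 | macrocyclic ring D phenol (tetramethoxy cyclophane) | Oc1cccc2c1CCc1cc(OC)c(OC)c(c1)Oc1ccc(cc1)CCc1ccc(OC)c(OC)c1O2 | intermediate
21 | macrocyclic ring D aryl triflate | O=S(=O)(Oc1cccc2c1CCc1cc(OC)c(OC)c(c1)Oc1ccc(cc1)CCc1ccc(OC)c(OC)c1O2)C(F)(F)F | intermediate
22 | tetra-O-methyl ether of the target | c1ccc2c(c1)CCc1cc(OC)c(OC)c(c1)Oc1ccc(cc1)CCc1ccc(OC)c(OC)c1O2 | intermediate
23 | CNP0114693.0 | Oc1cc2cc(c1O)Oc1ccc(cc1)CCc1ccc(O)c(O)c1Oc1ccccc1CC2 | target

## Step count and risks

Total: 15 steps. Longest linear sequence: 13 steps (from 1 through steps 1–3 and 6–15); the branch from 5 is 12 steps.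

**Step 11 (key step).** The most likely failure is intermolecular substitution outrunning ring closure, giving dimers and oligomers, or a slow reaction because both the phenoxide and the 2-alkylated β-carbon are crowded. Carbonate may also hydrolyse the chloroenone back to the dione.

Fallback: give up the chloroenone and close the same C–O–D bond on an aromatic ring D by copper-mediated Ullmann coupling. It sets out from 5 and returns at 22.
- Wittig reaction of 5 with (2-bromobenzyl)triphenylphosphonium bromide and excess KOtBu would give 5-[2-(2-bromophenyl)ethenyl]-2,3-dimethoxyphenol F1.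
- SNAr with 7 (K2CO3, DMF) would give 4-{5-[2-(2-bromophenyl)ethenyl]-2,3-dimethoxyphenoxy}benzaldehyde F2.
- Wittig reaction with ylide 9 would give the bis-stilbene benzyl ether F3.
- Diimide (TsNHNH2, NaOAc, aqueous DME, reflux) would saturate both alkenes without touching bromine or benzyl, giving F4.
- BCl3 with pentamethylbenzene at −78 °C would remove the benzyl group to give the seco phenol aryl bromide F5.
- CuI (copper iodide), N,N-dimethylglycine and Cs2CO3 in dioxane under dilution would close the ring to 22.

This route has no aromatisation or deoxygenation steps, but it brings back the hindered arylation.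

**Step 8.** The arylacetaldehyde may self-condense by enamine aldol chemistry, or a second dione may add to 13 before hydride transfer.

Fallback: alkylation of a masked dione, setting out from 11 and returning at 14.
- NaBH4 would give the 2-arylethanol F6.
- I2, PPh3 and imidazole would give the 2-arylethyl iodide F7.
- 1,5-Dimethoxycyclohexa-1,4-diene, lithiated at C6 with t-BuLi in THF at −78 °C, would be alkylated by F7 to give the 6-(2-arylethyl)-1,5-dimethoxycyclohexa-1,4-diene F8.
- Dilute HCl in THF would hydrolyse both enol ethers to 14.

**Step 10.** The free ring C phenol may be acylated by oxalyl chloride alongside the dione, consuming reagent and giving oxalate-bridged material.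

Fallback: mask the phenol as a silyl ether, setting out from 15 and returning at 16.
- Excess TBSCl and imidazole in DMF would give the bis-silyl compound F9 (aryl silyl ether and silyl enol ether).
- The silyl enol ether would hydrolyse on mildly acidic aqueous work-up to the aryl silyl ether dione F10.
- Oxalyl chloride with catalytic DMF would give the silyl-protected chloroenone F11.
- TBAF buffered with acetic acid in THF at 0 °C would release 16 without triggering cyclisation.

**Step 12.** Electrophilic iodination of the electron-rich rings A and C or of the product phenol may compete with α′-iodination. Benzylic oxidation and hydrolysis of the vinylogous ester by the HI and water formed are further concerns. Adventitious aryl iodides would be reduced in step 14, but the losses remain.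

Fallback: dehydrogenation through the kinetic enolate, setting out from 18 and returning at 20.
- LDA in THF at −78 °C followed by PhSeBr would give the 6-(phenylselanyl) ketone F12.
- H2O2 with pyridine in CH2Cl2 would oxidise it to the selenoxide, which undergoes syn-elimination; the resulting dienone tautomerises to 20.

## Further compounds

F1 | step 11 | 5-[2-(2-bromophenyl)ethenyl]-2,3-dimethoxyphenol | COc1cc(C=Cc2ccccc2Br)cc(O)c1OC
F2 | step 11 | 4-{5-[2-(2-bromophenyl)ethenyl]-2,3-dimethoxyphenoxy}benzaldehyde | COc1cc(C=Cc2ccccc2Br)cc(Oc2ccc(C=O)cc2)c1OC
F3 | step 11 | bis-stilbene benzyl ether aryl bromide | COc1cc(C=Cc2ccccc2Br)cc(Oc2ccc(C=Cc3ccc(OC)c(OC)c3OCc3ccccc3)cc2)c1OC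
F4 | step 11 | saturated benzyl ether aryl bromide | COc1cc(CCc2ccccc2Br)cc(Oc2ccc(CCc3ccc(OC)c(OC)c3OCc3ccccc3)cc2)c1OC
F5 | step 11 | seco phenol aryl bromide | COc1cc(CCc2ccccc2Br)cc(Oc2ccc(CCc3ccc(OC)c(OC)c3O)cc2)c1OC
F6 | step 8 | 2-{3-[4-(2-[2-(benzyloxy)-3,4-dimethoxyphenyl]ethenyl)phenoxy]-4,5-dimethoxyphenyl}ethanol | OCCc1cc(OC)c(OC)c(c1)Oc1ccc(cc1)C=Cc1ccc(OC)c(OC)c1OCc1ccccc1
F7 | step 8 | corresponding 2-arylethyl iodide | ICCc1cc(OC)c(OC)c(c1)Oc1ccc(cc1)C=Cc1ccc(OC)c(OC)c1OCc1ccccc1
F8 | step 8 | 6-(2-arylethyl)-1,5-dimethoxycyclohexa-1,4-diene | COC1=CCC=C(OC)C1CCc1cc(OC)c(OC)c(c1)Oc1ccc(cc1)C=Cc1ccc(OC)c(OC)c1OCc1ccccc1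
F9 | step 10 | bis(tert-butyldimethylsilyl) derivative of 15 (aryl silyl ether and silyl enol ether) | CC(C)(C)[Si](C)(C)OC1=C(CCc2cc(OC)c(OC)c(c2)Oc2ccc(cc2)CCc2ccc(OC)c(OC)c2O[Si](C)(C)C(C)(C)C)C(=O)CCC1
F10 | step 10 | aryl tert-butyldimethylsilyl ether of 15 | O=C1CCCC(=O)C1CCc1cc(OC)c(OC)c(c1)Oc1ccc(cc1)CCc1ccc(OC)c(OC)c1O[Si](C)(C)C(C)(C)C
F11 | step 10 | aryl tert-butyldimethylsilyl ether of 16 | ClC1=C(CCc2cc(OC)c(OC)c(c2)Oc2ccc(cc2)CCc2ccc(OC)c(OC)c2O[Si](C)(C)C(C)(C)C)C(=O)CCC1
F12 | step 12 | 6-(phenylselanyl) derivative of 18 | O=C1C([Se]c3ccccc3)CCC2=C1CCc1cc(OC)c(OC)c(c1)Oc1ccc(cc1)CCc1ccc(OC)c(OC)c1O2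
A1 | alternative 1 | 17-membered aryl arylacetate macrolactone | O=C1Cc2ccccc2Oc2c(OC)c(OC)ccc2CCc2ccc(cc2)Oc2cccc(OC)c2O1
A2 | alternative 1 | macrocyclic para-hydroxy deoxybenzoin | COc1cc2cc(c1O)Oc1ccc(cc1)CCc1ccc(OC)c(OC)c1Oc1ccccc1CC2=O
A3 | alternative 2 | seco buta-1,3-dien-2-yl ether alkyne | C=CC(=C)Oc1cc(CCc2ccccc2Oc2c(CCC#C)ccc(OC)c2OC)cc(OC)c1OC
A4 | alternative 2 | macrocycle with ring B as 1,4-cyclohexadiene | COc1cc2cc(c1OC)OC1=CCC(=CC1)CCc1ccc(OC)c(OC)c1Oc1ccccc1CC2
A5 | alternative 3 | seco 2,6-dibromophenol 2,6-dichlorophenol | Oc1c(Br)cc(CCc2ccccc2Oc2c(CCc3cc(Cl)c(O)c(Cl)c3)ccc(OC)c2OC)cc1Br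
A6 | alternative 3 | bromo dichloro macrocycle | Oc1c(Br)cc2cc1Oc1c(Cl)cc(cc1Cl)CCc1ccc(OC)c(OC)c1Oc1ccccc1CC2
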